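**Plan**
- C3 of the chromane-2,4-dione lies between the lactone carbonyl C2 and the ketone carbonyl C4 and carries an electron-rich aryl and a prenyl group. Such a carbon is a diazo-1,3-dicarbonyl carbon in disguise, so the first cuts are C3–aryl and C3–CH2.
- Further cuts: the diazo group, C4–C4a and O1–C2 of the pyranone, the bond from ring A (C6) to the cyclohexene, and the two Diels–Alder bonds of the cyclohexene.
- Forward: chalcone and isoprene close the cyclohexene; Friedel–Crafts allylation joins phloroglucinol as ring A; Meldrum's acid and ring closure build the pyranone; diazo transfer; one-pot arylation/prenylation at C3; desilylation.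
- Stereochemistry: the aryl-bearing ring carbon comes from a chiral borate Diels–Alder reaction, the aroyl-bearing carbon from kinetic protonation (cis to the aryl), the ring A-bearing carbon from Friedel–Crafts attack trans to the aroyl group, and C3 from the chiral palladium catalyst.

Key step: step 15

Abbreviation: TBS = tert-butyldimethylsilyl; TBSO = tert-butyldimethylsilyloxy.
Assumption: the (R,R)-bisphosphine is taken to induce the configuration drawn; should it induce the opposite sense, its mirror-image ligand is used and nothing else changes.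

**Route**

Step 1
Reactants: 1 2,4-dihydroxybenzaldehyde
Product: 2 2,4-bis(TBSO)benzaldehyde
Conditions: TBSCl (2.5 equiv), imidazole, DMF, rt
Reagents that add atoms: tert-butyldimethylsilyl chloride, CC(C)(C)[Si](C)(C)Cl
Why: Phenol silylation with a silyl chloride and imidazole, the excess reagent also capturing the hydrogen-bonded ortho hydroxyl.

Step 2
Reactants: 3 2',4'-dihydroxyacetophenone
Product: 4 1-[4-(TBSO)-2-hydroxyphenyl]ethanone
Conditions: TBSCl (1.05 equiv), imidazole, CH2Cl2, 0 °C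
Reagents that add atoms: tert-butyldimethylsilyl chloride, CC(C)(C)[Si](C)(C)Cl
Why: Chemoselective phenol silylation, the 2'-hydroxyl being held in a hydrogen bond to the ketone and left free for boron chelation in step 4.

Step 3
Reactants: 4 1-[4-(TBSO)-2-hydroxyphenyl]ethanone; 2 2,4-bis(TBSO)benzaldehyde
Product: 6 (E)-3-[2,4-bis(TBSO)phenyl]-1-[4-(TBSO)-2-hydroxyphenyl]prop-2-en-1-one, via aldol adduct 5 (not isolated)
Conditions: LiN(SiMe3)2 (2.2 equiv), THF, −78 °C; 2; AcOH, −78 °C; then pTsOH·H2O (cat.), CH2Cl2, rt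
Reagents that add atoms: none
Why: Crossed aldol condensation (Claisen–Schmidt type) through the ketone dianion, the cold quench preventing silyl migration to the aldolate and the acid-catalysed loss of water from the electron-rich benzylic alcohol giving the E-enone.

Step 4
Reactants: 6 (E)-3-[2,4-bis(TBSO)phenyl]-1-[4-(TBSO)-2-hydroxyphenyl]prop-2-en-1-one; 7 isoprene
Product: 8 [(1R,6R)-6-[2,4-bis(TBSO)phenyl]-4-methylcyclohex-3-en-1-yl][4-(TBSO)-2-hydroxyphenyl]methanone (trans)
Conditions: B(OPh)3 (20 mol%), VANOL [3,3'-diphenyl-2,2'-bi-1-naphthol] (20 mol%, using the enantiomer that gives the (1R,6R)-adduct), 7 (10 equiv), 4 Å MS, PhCF3, 40 °C, sealed tube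
Reagents that add atoms: none
Why: Chiral borate-promoted asymmetric Diels–Alder reaction of a 2'-hydroxychalcone, in which the chalcone chelates boron through phenoxide and carbonyl, the binaphthol blocks one enone face so that the aryl-bearing carbon is formed R, the E-alkene makes the adduct trans, and Lewis acid activation gives the para regioisomer.

Step 5
Reactants: 8 trans ketone with free 2'-hydroxyl
Product: 9 [(1R,6R)-6-[2,4-bis(TBSO)phenyl]-4-methylcyclohex-3-en-1-yl][2,4-bis(TBSO)phenyl]methanone (trans)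
Conditions: TBSOTf, 2,6-lutidine, CH2Cl2, 0 °C
Reagents that add atoms: tert-butyldimethylsilyl triflate, CC(C)(C)[Si](C)(C)OS(=O)(=O)C(F)(F)F
Why: Silylation of the chelated phenol with a silyl triflate and a hindered base, which removes the acidic proton before enolate chemistry.

Step 6
Reactants: 9 trans ketone
Product: 11 [(1S,6R)-6-[2,4-bis(TBSO)phenyl]-4-methylcyclohex-3-en-1-yl][2,4-bis(TBSO)phenyl]methanone (cis), via potassium enolate 10 (not isolated)
Conditions: KN(SiMe3)2, THF, −78 °C; AcOH in THF, −78 °C; recovered trans ketone is recycled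
Reagents that add atoms: none
Why: Deprotonation followed by kinetic protonation of the exocyclic enolate, in which allylic 1,3-strain turns the neighbouring aryl group axial and the proton is delivered to the face away from it, so the less stable cis ketone (new centre S) should form while the aryl-bearing carbon is untouched.

Step 7
Reactants: 11 cis ketone
Product: 14 [(1S,6R)-6-[2,4-bis(TBSO)phenyl]-4-hydroxy-4-methylcyclohex-2-en-1-yl][2,4-bis(TBSO)phenyl]methanone (both C4 epimers), via hydroxy selenide 12 (not isolated), via selenoxide 13 (not isolated)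
Conditions: N-(phenylseleno)phthalimide, H2O, camphorsulfonic acid (cat.), CH2Cl2, rt; then 30% H2O2, pyridine, THF, 0 °C → rt
Reagents that add atoms: water, O
Why: Hydroxyselenation of the trisubstituted alkene (water opens the seleniranium ion at the tertiary carbon) followed by selenoxide syn-elimination, which can only run away from the carbinol carbon and so gives the transposed tertiary allylic alcohol, whose carbinol configuration is irrelevant because step 8 ionises it.

Step 8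
Reactants: 14 tertiary allylic alcohol; 15 phloroglucinol
Product: 16 2-[(1R,5R,6R)-6-[2,4-bis(TBSO)benzoyl]-5-[2,4-bis(TBSO)phenyl]-3-methylcyclohex-2-en-1-yl]benzene-1,3,5-triol
Conditions: 15 (5 equiv), pTsOH·H2O (10 mol%), MgSO4, CH2Cl2/THF, −10 °C
Reagents that add atoms: none
Why: Friedel–Crafts allylation of a phloroglucinol with a cyclic tertiary allylic alcohol (the terpenylation used for menthadienyl resorcinols), in which the allyl cation is attacked at its secondary terminus from the face opposite the cis aroyl and aryl groups, setting the new centre R (trans to the aroyl group), and the threefold symmetry of the nucleophile leaves no regiochemical choice.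

Step 9
Reactants: 16 cyclohexenyl phloroglucinol; 17 Meldrum's acid
Product: 18 3-{3,5-dihydroxy-4-[(1R,5R,6R)-6-[2,4-bis(TBSO)benzoyl]-5-[2,4-bis(TBSO)phenyl]-3-methylcyclohex-2-en-1-yl]phenoxy}-3-oxopropanoic acid
Conditions: 17 (1.1 equiv), toluene, 90 °C
Reagents that add atoms: none
Why: Ring-opening acylation of a phenol by Meldrum's acid with loss of acetone, expected at the para hydroxyl because the other two are flanked by the bulky cyclohexenyl group.

Step 10
Reactants: 18 aryl hydrogen malonate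
Product: 20 3-{3,5-bis(TBSO)-4-[(1R,5R,6R)-6-[2,4-bis(TBSO)benzoyl]-5-[2,4-bis(TBSO)phenyl]-3-methylcyclohex-2-en-1-yl]phenoxy}-3-oxopropanoic acid, via silyl ester 19 (not isolated)
Conditions: TBSOTf (3.5 equiv), 2,6-lutidine, CH2Cl2, 0 °C; aqueous citric acid work-up
Reagents that add atoms: tert-butyldimethylsilyl triflate, CC(C)(C)[Si](C)(C)OS(=O)(=O)C(F)(F)F
Why: Silyl triflate silylation of the two hindered phenols, the silyl ester formed alongside being hydrolysed on work-up.

Step 11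
Reactants: 20 bis-silylated aryl hydrogen malonate
Product: 22 5,7-bis(TBSO)-6-[(1R,5R,6R)-6-[2,4-bis(TBSO)benzoyl]-5-[2,4-bis(TBSO)phenyl]-3-methylcyclohex-2-en-1-yl]-4-hydroxy-2H-chromen-2-one, via mixed anhydride 21 (not isolated)
Conditions: (CF3CO)2O (2 equiv), CH2Cl2, 0 °C → rt
Reagents that add atoms: none
Why: Intramolecular Friedel–Crafts acylation through the mixed trifluoroacetic anhydride, the two positions ortho to the ester oxygen being equivalent and each activated by an ortho and a para silyloxy group, so a single 4-hydroxycoumarin should result without strong protic acid.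

Step 12
Reactants: 22 4-hydroxycoumarin
Product: 23 3-diazo-5,7-bis(TBSO)-6-[(1R,5R,6R)-6-[2,4-bis(TBSO)benzoyl]-5-[2,4-bis(TBSO)phenyl]-3-methylcyclohex-2-en-1-yl]chromane-2,4-dione
Conditions: 4-acetamidobenzenesulfonyl azide, Et3N, MeCN, 0 °C → rt
Reagents that add atoms: 4-acetamidobenzenesulfonyl azide, CC(=O)Nc1ccc(cc1)S(=O)(=O)N=[N+]=[N-]
Why: Regitz diazo transfer to the 1,3-dicarbonyl carbon C3 of the 4-hydroxycoumarin.

Step 13
Reactants: 24 resorcinol
Product: 25 1,3-bis(TBSO)benzene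
Conditions: TBSCl (2.4 equiv), imidazole, DMF, rt
Reagents that add atoms: tert-butyldimethylsilyl chloride, CC(C)(C)[Si](C)(C)Cl
Why: Phenol silylation with a silyl chloride and imidazole.

Step 14
Reactants: 26 prenol
Product: 27 methyl prenyl carbonate
Conditions: ClCO2Me, pyridine, CH2Cl2, 0 °C
Reagents that add atoms: methyl chloroformate, COC(=O)Cl
Why: Acylation of the primary allylic alcohol with a chloroformate to give the carbonate used for ionisation by palladium.

Step 15
Reactants: 23 3-diazochromane-2,4-dione; 25 1,3-bis(TBSO)benzene; 27 methyl prenyl carbonate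
Product: 29 (3S)-3-[2,4-bis(TBSO)phenyl]-5,7-bis(TBSO)-6-[(1R,5R,6R)-6-[2,4-bis(TBSO)benzoyl]-5-[2,4-bis(TBSO)phenyl]-3-methylcyclohex-2-en-1-yl]-3-(3-methylbut-2-en-1-yl)chromane-2,4-dione, via enol 28 (not isolated)
Conditions: Rh2(OAc)4 (2 mol%), 25 (5 equiv), PhCF3, 70 °C; then Pd2(dba)3·CHCl3 (2.5 mol%), (1R,2R)-N,N'-cyclohexane-1,2-diylbis[2-(diphenylphosphino)benzamide] (7.5 mol%), 27 (1.5 equiv), CH2Cl2, 0 °C → rt
Reagents that add atoms: none
Why: Proposed new method: Rh2(OAc)4 expels N2 from 23 to give an electrophilic carbene at C3 that is attacked by excess 25 at the carbon para to one silyloxy group and ortho to the other, and rearomatisation with proton transfer gives enol 28; zerovalent palladium then ionises 27 to a cationic prenyl complex, CO2 and methoxide, the methoxide deprotonates 28, and the enolate attacks the unsubstituted allyl terminus from the face away from the metal to form the C3–CH2 bond. The closest known reaction types are dirhodium-carbene C–H arylation of cyclic diazo-1,3-dicarbonyl compounds by electron-rich arenes and palladium-catalysed asymmetric allylic alkylation of prochiral stabilised enolates, which have not been combined in one flask on a diazochromanedione. No ring is closed. The new stereocenter C3 is set as S by the chiral bisphosphine on palladium, which selects the enolate face independently of the distant cyclohexene stereocenters. The step needs intermolecular arylation to outrun reaction of the carbene with the substrate's own arenes and alkene, which the five-fold excess of 25 and the steric shielding of the silylated rings should secure. It also needs C- over O-prenylation and linear over branched attack, which follow from the reversibility of O-allylation under palladium and from the crowded quaternary centre forming at the less substituted allyl terminus.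

Step 16
Reactants: 29 per-silylated target
Product: 30 (3S)-3-(2,4-dihydroxyphenyl)-5,7-dihydroxy-6-[(1R,5R,6R)-6-(2,4-dihydroxybenzoyl)-5-(2,4-dihydroxyphenyl)-3-methylcyclohex-2-en-1-yl]-3-(3-methylbut-2-en-1-yl)chromane-2,4-dione
Conditions: HF·pyridine, pyridine, THF, 0 °C → rt
Reagents that add atoms: none
Why: Global fluoride desilylation of the eight aryl silyl ethers under mildly acidic conditions that should leave the β-keto lactone, the epimerisable aroyl-bearing carbon and the prenyl group untouched.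

**Compound list**

1 | 2,4-dihydroxybenzaldehyde | O=Cc1ccc(O)cc1O | starting material
2 | 2,4-bis(TBSO)benzaldehyde | O=Cc1ccc(O[Si](C)(C)C(C)(C)C)cc1O[Si](C)(C)C(C)(C)C | intermediate
3 | 2',4'-dihydroxyacetophenone | CC(=O)c1ccc(O)cc1O | starting material
4 | 1-[4-(TBSO)-2-hydroxyphenyl]ethanone | CC(=O)c1ccc(O[Si](C)(C)C(C)(C)C)cc1O | intermediate
5 | 3-[2,4-bis(TBSO)phenyl]-1-[4-(TBSO)-2-hydroxyphenyl]-3-hydroxypropan-1-one (racemic aldol adduct) | OC(CC(=O)c1ccc(O[Si](C)(C)C(C)(C)C)cc1O)c1ccc(O[Si](C)(C)C(C)(C)C)cc1O[Si](C)(C)C(C)(C)C | intermediate (not isolated)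
6 | (E)-3-[2,4-bis(TBSO)phenyl]-1-[4-(TBSO)-2-hydroxyphenyl]prop-2-en-1-one | O=C(/C=C/c1ccc(O[Si](C)(C)C(C)(C)C)cc1O[Si](C)(C)C(C)(C)C)c1ccc(O[Si](C)(C)C(C)(C)C)cc1O | intermediate
7 | isoprene | C=CC(C)=C | starting material
8 | [(1R,6R)-6-[2,4-bis(TBSO)phenyl]-4-methylcyclohex-3-en-1-yl][4-(TBSO)-2-hydroxyphenyl]methanone (trans) | C1C=C(C)C[C@@H](c2ccc(O[Si](C)(C)C(C)(C)C)cc2O[Si](C)(C)C(C)(C)C)[C@@H]1C(=O)c1ccc(O[Si](C)(C)C(C)(C)C)cc1O | intermediate
9 | [(1R,6R)-6-[2,4-bis(TBSO)phenyl]-4-methylcyclohex-3-en-1-yl][2,4-bis(TBSO)phenyl]methanone (trans) | C1C=C(C)C[C@@H](c2ccc(O[Si](C)(C)C(C)(C)C)cc2O[Si](C)(C)C(C)(C)C)[C@@H]1C(=O)c1ccc(O[Si](C)(C)C(C)(C)C)cc1O[Si](C)(C)C(C)(C)C | intermediate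
10 | potassium enolate of 9 (exocyclic enolate, aryl-bearing carbon unchanged) | [K+].[O-]C(=C1CC=C(C)C[C@H]1c1ccc(O[Si](C)(C)C(C)(C)C)cc1O[Si](C)(C)C(C)(C)C)c1ccc(O[Si](C)(C)C(C)(C)C)cc1O[Si](C)(C)C(C)(C)C | intermediate (not isolated)
11 | [(1S,6R)-6-[2,4-bis(TBSO)phenyl]-4-methylcyclohex-3-en-1-yl][2,4-bis(TBSO)phenyl]methanone (cis) | C1C=C(C)C[C@@H](c2ccc(O[Si](C)(C)C(C)(C)C)cc2O[Si](C)(C)C(C)(C)C)[C@H]1C(=O)c1ccc(O[Si](C)(C)C(C)(C)C)cc1O[Si](C)(C)C(C)(C)C | intermediate
12 | [(1S,6R)-6-[2,4-bis(TBSO)phenyl]-4-hydroxy-4-methyl-3-(phenylselanyl)cyclohexyl][2,4-bis(TBSO)phenyl]methanone (trans hydroxy selenide, diastereomer mixture at C3/C4) | C1C([Se]c2ccccc2)C(C)(O)C[C@@H](c2ccc(O[Si](C)(C)C(C)(C)C)cc2O[Si](C)(C)C(C)(C)C)[C@H]1C(=O)c1ccc(O[Si](C)(C)C(C)(C)C)cc1O[Si](C)(C)C(C)(C)C | intermediate (not isolated)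
13 | selenoxide of 12 | C1C([Se](=O)c2ccccc2)C(C)(O)C[C@@H](c2ccc(O[Si](C)(C)C(C)(C)C)cc2O[Si](C)(C)C(C)(C)C)[C@H]1C(=O)c1ccc(O[Si](C)(C)C(C)(C)C)cc1O[Si](C)(C)C(C)(C)C | intermediate (not isolated)
14 | [(1S,6R)-6-[2,4-bis(TBSO)phenyl]-4-hydroxy-4-methylcyclohex-2-en-1-yl][2,4-bis(TBSO)phenyl]methanone (both C4 epimers) | C1=CC(C)(O)C[C@@H](c2ccc(O[Si](C)(C)C(C)(C)C)cc2O[Si](C)(C)C(C)(C)C)[C@H]1C(=O)c1ccc(O[Si](C)(C)C(C)(C)C)cc1O[Si](C)(C)C(C)(C)C | intermediate
15 | phloroglucinol | Oc1cc(O)cc(O)c1 | starting material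
16 | 2-[(1R,5R,6R)-6-[2,4-bis(TBSO)benzoyl]-5-[2,4-bis(TBSO)phenyl]-3-methylcyclohex-2-en-1-yl]benzene-1,3,5-triol | Oc1cc(O)c([C@@H]2C=C(C)C[C@@H](c3ccc(O[Si](C)(C)C(C)(C)C)cc3O[Si](C)(C)C(C)(C)C)[C@H]2C(=O)c2ccc(O[Si](C)(C)C(C)(C)C)cc2O[Si](C)(C)C(C)(C)C)c(O)c1 | intermediate
17 | Meldrum's acid | CC1(C)OC(=O)CC(=O)O1 | starting material
18 | aryl hydrogen malonate at the para oxygen of 16 | OC(=O)CC(=O)Oc1cc(O)c([C@@H]2C=C(C)C[C@@H](c3ccc(O[Si](C)(C)C(C)(C)C)cc3O[Si](C)(C)C(C)(C)C)[C@H]2C(=O)c2ccc(O[Si](C)(C)C(C)(C)C)cc2O[Si](C)(C)C(C)(C)C)c(O)c1 | intermediate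
19 | TBS ester of 20 (both ring A phenols also silylated) | CC(C)(C)[Si](C)(C)OC(=O)CC(=O)Oc1cc(O[Si](C)(C)C(C)(C)C)c([C@@H]2C=C(C)C[C@@H](c3ccc(O[Si](C)(C)C(C)(C)C)cc3O[Si](C)(C)C(C)(C)C)[C@H]2C(=O)c2ccc(O[Si](C)(C)C(C)(C)C)cc2O[Si](C)(C)C(C)(C)C)c(O[Si](C)(C)C(C)(C)C)c1 | intermediate (not isolated)
20 | aryl hydrogen malonate with both ring A phenols as TBS ethers | OC(=O)CC(=O)Oc1cc(O[Si](C)(C)C(C)(C)C)c([C@@H]2C=C(C)C[C@@H](c3ccc(O[Si](C)(C)C(C)(C)C)cc3O[Si](C)(C)C(C)(C)C)[C@H]2C(=O)c2ccc(O[Si](C)(C)C(C)(C)C)cc2O[Si](C)(C)C(C)(C)C)c(O[Si](C)(C)C(C)(C)C)c1 | intermediate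
21 | mixed trifluoroacetic anhydride of 20 | FC(F)(F)C(=O)OC(=O)CC(=O)Oc1cc(O[Si](C)(C)C(C)(C)C)c([C@@H]2C=C(C)C[C@@H](c3ccc(O[Si](C)(C)C(C)(C)C)cc3O[Si](C)(C)C(C)(C)C)[C@H]2C(=O)c2ccc(O[Si](C)(C)C(C)(C)C)cc2O[Si](C)(C)C(C)(C)C)c(O[Si](C)(C)C(C)(C)C)c1 | intermediate (not isolated)
22 | 5,7-bis(TBSO)-6-[(1R,5R,6R)-cyclohexenyl]-4-hydroxy-2H-chromen-2-one | OC1=CC(=O)Oc2cc(O[Si](C)(C)C(C)(C)C)c([C@@H]3C=C(C)C[C@@H](c4ccc(O[Si](C)(C)C(C)(C)C)cc4O[Si](C)(C)C(C)(C)C)[C@H]3C(=O)c5ccc(O[Si](C)(C)C(C)(C)C)cc5O[Si](C)(C)C(C)(C)C)c(O[Si](C)(C)C(C)(C)C)c12 | intermediate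
23 | 3-diazo-5,7-bis(TBSO)-6-[(1R,5R,6R)-cyclohexenyl]chromane-2,4-dione | [N-]=[N+]=C1C(=O)Oc6cc(O[Si](C)(C)C(C)(C)C)c([C@@H]3C=C(C)C[C@@H](c4ccc(O[Si](C)(C)C(C)(C)C)cc4O[Si](C)(C)C(C)(C)C)[C@H]3C(=O)c5ccc(O[Si](C)(C)C(C)(C)C)cc5O[Si](C)(C)C(C)(C)C)c(O[Si](C)(C)C(C)(C)C)c6C1=O | intermediate
24 | resorcinol | Oc1cccc(O)c1 | starting material
25 | 1,3-bis(TBSO)benzene | CC(C)(C)[Si](C)(C)Oc1cccc(O[Si](C)(C)C(C)(C)C)c1 | intermediate
26 | prenol | CC(C)=CCO | starting material
27 | methyl prenyl carbonate | COC(=O)OCC=C(C)C | intermediate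
28 | 3-[2,4-bis(TBSO)phenyl]-5,7-bis(TBSO)-6-[(1R,5R,6R)-cyclohexenyl]-4-hydroxy-2H-chromen-2-one | OC1=C(c2ccc(O[Si](C)(C)C(C)(C)C)cc2O[Si](C)(C)C(C)(C)C)C(=O)Oc6cc(O[Si](C)(C)C(C)(C)C)c([C@@H]3C=C(C)C[C@@H](c4ccc(O[Si](C)(C)C(C)(C)C)cc4O[Si](C)(C)C(C)(C)C)[C@H]3C(=O)c5ccc(O[Si](C)(C)C(C)(C)C)cc5O[Si](C)(C)C(C)(C)C)c(O[Si](C)(C)C(C)(C)C)c16 | intermediate (not isolated)
29 | per-silylated target, (3S)-3-aryl-3-prenylchromane-2,4-dione with eight TBS ethers | CC(C)=CC[C@@]1(c2ccc(O[Si](C)(C)C(C)(C)C)cc2O[Si](C)(C)C(C)(C)C)C(=O)Oc6cc(O[Si](C)(C)C(C)(C)C)c([C@@H]3C=C(C)C[C@@H](c4ccc(O[Si](C)(C)C(C)(C)C)cc4O[Si](C)(C)C(C)(C)C)[C@H]3C(=O)c5ccc(O[Si](C)(C)C(C)(C)C)cc5O[Si](C)(C)C(C)(C)C)c(O[Si](C)(C)C(C)(C)C)c6C1=O | intermediate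
30 | (3S)-3-(2,4-dihydroxyphenyl)-5,7-dihydroxy-6-[(1R,5R,6R)-6-(2,4-dihydroxybenzoyl)-5-(2,4-dihydroxyphenyl)-3-methylcyclohex-2-en-1-yl]-3-(3-methylbut-2-en-1-yl)chromane-2,4-dione | CC(C)=CC[C@@]1(c2ccc(O)cc2O)C(=O)Oc2cc(O)c([C@@H]3C=C(C)C[C@@H](c4ccc(O)cc4O)[C@H]3C(=O)c3ccc(O)cc3O)c(O)c2C1=O | target

**Totals and risks**

Total steps: 16. Longest linear sequence: 13 (steps 1, 3 to 12, 15, 16).

Steps most likely to fail:

1. Step 15 (Proposed new method). The carbene may insert into the substrate's own silylated arenes or react at the peri silyloxy oxygen instead of being intercepted by 25. In the second stage, prenylation may stay at oxygen, go to the branched terminus, or proceed with poor enantioface discrimination at the hindered enol. Fallback with known chemistry, setting out from 22: plumbation of 25 with Pb(OAc)4 gives [2,4-bis(TBSO)phenyl]lead triacetate F1, which arylates 22 at C3 under Pinhey conditions (pyridine, CHCl3, 40 °C) to give 28, now isolated. A separate Tsuji–Trost allylation of 28 with 27, Pd2(dba)3·CHCl3 and the same bisphosphine then returns to the route at 29.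

2. Step 6. Protonation may show poor facial selectivity, the ortho silyl group may migrate to the enolate oxygen, or the cis ketone may re-equilibrate to trans during quench and work-up. Fallback, setting out from 9: soft enolisation with trimethylsilyl triflate and Et3N gives the trimethylsilyl enol ether F2. This is protonated at −78 °C in toluene by the SnCl4 complex of (R)-BINOL (the binaphthol enantiomer that reinforces the substrate bias), so that the proton donor rather than the substrate controls the face. The route is rejoined at 11.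

3. Step 9. Acylation may spread to the two hindered hydroxyls or go twice, and the malonic half-ester may lose CO2 on heating. Fallback, setting out from 16: silylation at −78 °C with one equivalent of triethylsilyl chloride gives the para triethylsilyl ether F3. TBSOTf and 2,6-lutidine then cap the two hindered phenols to give F4, and AcOH/THF/H2O removes only the triethylsilyl group to give the para phenol F5. Heating F5 with 17 in toluene gives the acid directly, and the route is rejoined at 20.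

**Further compounds**

F1 | step 15 | [2,4-bis(TBSO)phenyl]lead triacetate | CC(=O)O[Pb](OC(C)=O)(OC(C)=O)c1ccc(O[Si](C)(C)C(C)(C)C)cc1O[Si](C)(C)C(C)(C)C
F2 | step 6 | trimethylsilyl enol ether of 9 | C[Si](C)(C)OC(=C1CC=C(C)C[C@H]1c1ccc(O[Si](C)(C)C(C)(C)C)cc1O[Si](C)(C)C(C)(C)C)c1ccc(O[Si](C)(C)C(C)(C)C)cc1O[Si](C)(C)C(C)(C)C
F3 | step 9 | para triethylsilyl ether of 16 | CC[Si](CC)(CC)Oc1cc(O)c([C@@H]2C=C(C)C[C@@H](c3ccc(O[Si](C)(C)C(C)(C)C)cc3O[Si](C)(C)C(C)(C)C)[C@H]2C(=O)c2ccc(O[Si](C)(C)C(C)(C)C)cc2O[Si](C)(C)C(C)(C)C)c(O)c1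
F4 | step 9 | para triethylsilyl ether with both flanking phenols as TBS ethers | CC[Si](CC)(CC)Oc1cc(O[Si](C)(C)C(C)(C)C)c([C@@H]2C=C(C)C[C@@H](c3ccc(O[Si](C)(C)C(C)(C)C)cc3O[Si](C)(C)C(C)(C)C)[C@H]2C(=O)c2ccc(O[Si](C)(C)C(C)(C)C)cc2O[Si](C)(C)C(C)(C)C)c(O[Si](C)(C)C(C)(C)C)c1
F5 | step 9 | para phenol with both flanking phenols as TBS ethers | Oc1cc(O[Si](C)(C)C(C)(C)C)c([C@@H]2C=C(C)C[C@@H](c3ccc(O[Si](C)(C)C(C)(C)C)cc3O[Si](C)(C)C(C)(C)C)[C@H]2C(=O)c2ccc(O[Si](C)(C)C(C)(C)C)cc2O[Si](C)(C)C(C)(C)C)c(O[Si](C)(C)C(C)(C)C)c1
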